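**Retrosynthetic overview** (longipinane numbering: C1 ketone, C2=C3 enone with C12 methyl, bridgeheads C4 and C11, cyclobutane C4–C5–C11–C10, bridge C6(C13H2O, C14H3)–C7(OAc)–C8–C9(OSen), C15 methyl on C10)
1. The angelate and the PMB group come off last; the key disconnection is C5–C6, which opens the seven-membered ring C5–C6–C7–C8–C9–C10–C11 to a bicyclo[3.1.1]hept-3-ene-2,6-dione whose C5 carbonyl is masked as a tosylhydrazone and whose C10 chain ends in a 2-(alkoxymethyl)allyl acetate.
2. Enabling feature: C5 and C10 lie 1,3 across the cyclobutane and their bonds anti to the C1–C3 bridge are syn-axial, so the C10 chain hangs under a trigonal C5. C6 (CH3, CH2O) next to C7–O is the retron of a methyl ketone/2-(alkoxymethyl)acrolein aldol, whose 1,1-disubstituted alkene gives the C6 radical and the C14 methyl by H-atom transfer.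
3. The cyclobutane and both six-membered rings of the core are made together from an acyclic trienoic acid by intramolecular vinylketene–alkene [2+2]; C5 is the ketene carbonyl, and the C1 silyloxy centre (later the ketone) steers the face.
4. The chain comes from 2,3-dimethylfuran (C1–C3, C10–C12, C15), a vinylogous Mukaiyama aldol (C1 carbinol), a boron aldol and an Evans–Tishchenko reduction (C7/C9 anti-diol with the acetate already on O7).
5. Ring order: bicyclo[3.1.1] core in step 12, seven-membered ring last in step 16.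

Key step: step 16

Assumption: the chiral promoters of steps 4 and 8 are named in the enantiomeric form assumed to attack the aldehyde Si face (step 4) and Re face (step 8); if a model aldol shows the opposite sense, the mirror-image promoter is used and nothing else changes.

Step 1
Reactants: 1 2,3-dimethylfuran
Product: 3 (E)-3-methyl-4-oxopent-2-enal, via (Z)-3-methyl-4-oxopent-2-enal 2 (not isolated)
Conditions: NBS, NaHCO3, acetone/H2O (10:1), −20 °C; then pyridine, rt
Reagents that add atoms: water, O
Why: Oxidative furan ring opening (bromination, hydrolysis of the 2,5-adduct) should give the cis keto-enal, which pyridine isomerizes to the E isomer needed for the later trisubstituted alkene.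

Step 2
Reactants: 4 3-methylbut-2-enoic acid
Product: 5 tert-butyl 3-methylbut-2-enoate
Conditions: tert-butyl 2,2,2-trichloroacetimidate, BF3·OEt2 (cat.), cyclohexane/CH2Cl2, rt
Reagents that add atoms: tert-butyl 2,2,2-trichloroacetimidate, CC(C)(C)OC(=N)C(Cl)(Cl)Cl
Why: Acid-catalysed imidate tert-butylation of a carboxylic acid should give an ester that can later be cleaved without hydrolysing an acetate.

Step 3
Reactants: 5 tert-butyl 3-methylbut-2-enoate
Product: 6 tert-butyl[(1-tert-butoxy-3-methylbuta-1,3-dien-1-yl)oxy]dimethylsilane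
Conditions: LiN(iPr)2, THF, −78 °C; TBSCl, DMPU, −78 °C to rt
Reagents that add atoms: tert-butyl(chloro)dimethylsilane, CC(C)(C)[Si](C)(C)Cl
Why: γ-Deprotonation of the senecioate and O-silylation of the dienolate is the standard preparation of silyl dienol ethers for vinylogous aldol reactions.

Step 4
Reactants: 3 (E)-3-methyl-4-oxopent-2-enal; 6 silyl dienolate
Product: 8 tert-butyl (2E,5S,6E)-5-hydroxy-3,7-dimethyl-8-oxonona-2,6-dienoate, via trichlorosilyl ether 7 (not isolated)
Conditions: SiCl4, (S,S)-1,1'-binaphthyl-2,2'-diamine-derived bisphosphoramide (5 mol%), iPr2NEt (cat.), CH2Cl2, −78 °C; then sat. aq. NaHCO3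
Reagents that add atoms: none
Why: In this Lewis-base-activated SiCl4 vinylogous Mukaiyama aldol the dienolate should add through its γ-carbon to the aldehyde only (the ketone is inert), giving the E-enoate, and the chiral silicon cation selects the aldehyde Si face to set 5S.

Step 5
Reactants: 8 δ-hydroxy ester
Product: 9 tert-butyl (2E,5S,6E)-5-[(tert-butyldimethylsilyl)oxy]-3,7-dimethyl-8-oxonona-2,6-dienoate
Conditions: TBSCl, imidazole, DMF, rt
Reagents that add atoms: tert-butyl(chloro)dimethylsilane, CC(C)(C)[Si](C)(C)Cl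
Why: Routine silylation protects the carbinol that later directs the cycloaddition and becomes the C1 ketone.

Step 6
Reactants: 10 2-methylidenepropane-1,3-diol
Product: 11 2-{[(4-methoxybenzyl)oxy]methyl}prop-2-en-1-ol
Conditions: NaH (1 equiv), 4-methoxybenzyl chloride, Bu4NI (cat.), THF, 0 °C to rt, excess diol
Reagents that add atoms: 4-methoxybenzyl chloride, COc1ccc(CCl)cc1
Why: Williamson mono-etherification of the symmetric diol (used in excess) should give the mono-PMB ether.

Step 7
Reactants: 11 mono-PMB ether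
Product: 12 2-{[(4-methoxybenzyl)oxy]methyl}prop-2-enal
Conditions: MnO2, CH2Cl2, rt
Reagents that add atoms: none
Why: MnO2 oxidizes the allylic alcohol to the 2-substituted acrolein without touching the PMB ether.

Step 8
Reactants: 9 silyloxy methyl ketone; 12 2-substituted acrolein
Product: 15 tert-butyl (2E,5S,6E,10R)-5-[(tert-butyldimethylsilyl)oxy]-10-hydroxy-11-{[(4-methoxybenzyl)oxy]methyl}-3,7-dimethyl-8-oxododeca-2,6,11-trienoate, via boron enolate 13 (not isolated), via boron aldolate 14 (not isolated)
Conditions: (−)-Ipc2BCl, Et3N, Et2O, −78 to 0 °C; 12, −78 to −20 °C; H2O2, pH 7 buffer, MeOH, 0 °C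
Reagents that add atoms: none
Why: Reagent-controlled boron aldol of a methyl ketone through a cyclic six-membered transition state, in which the isopinocampheyl ligands select the aldehyde Re face, should set 10R (the later C7) independently of the remote C5 centre.

Step 9
Reactants: 15 β-hydroxy enone; 16 acetaldehyde
Product: 17 tert-butyl (2E,5S,6E,8R,10R)-10-acetoxy-5-[(tert-butyldimethylsilyl)oxy]-8-hydroxy-11-{[(4-methoxybenzyl)oxy]methyl}-3,7-dimethyldodeca-2,6,11-trienoate
Conditions: SmI2 (0.3 equiv), THF, −10 °C, short reaction time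
Reagents that add atoms: acetaldehyde 16, CC=O
Why: In the Evans–Tishchenko reduction the hemiacetal bound to trivalent samarium delivers hydride to the ketone through a chair-like six-membered transition state, which should give the 1,3-anti diol (8R) and leave the acetate on O10, exactly the ester pattern of the target.

Step 10
Reactants: 17 anti-diol monoacetate; 4 3-methylbut-2-enoic acid
Product: 18 tert-butyl (2E,5S,6E,8R,10R)-10-acetoxy-5-[(tert-butyldimethylsilyl)oxy]-11-{[(4-methoxybenzyl)oxy]methyl}-3,7-dimethyl-8-[(3-methylbut-2-enoyl)oxy]dodeca-2,6,11-trienoate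
Conditions: DCC, DMAP (cat.), CH2Cl2, 0 °C
Reagents that add atoms: 3-methylbut-2-enoic acid 4, CC(C)=CC(=O)O
Why: Steglich esterification of the free allylic alcohol at 0 °C should outrun 1,3-acetyl migration and install the senecioate.

Step 11
Reactants: 18 tert-butyl ester
Product: 20 (2E,5S,6E,8R,10R)-trienoic acid, via trimethylsilyl ester 19 (not isolated)
Conditions: TMSOTf, 2,6-lutidine, CH2Cl2, 0 °C; then pH 7 buffer
Reagents that add atoms: none
Why: Silyl triflate cleavage of a tert-butyl ester (O-silylation, loss of 2-methylpropene) is non-hydrolytic, so the acetate, senecioate, TBS and PMB groups should survive.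

Step 12
Reactants: 20 trienoic acid
Product: 23 2-silyloxy-4-methylidene-bicyclo[3.1.1]heptan-6-one, via acid chloride 21 (not isolated), via vinylketene 22 (not isolated)
Conditions: 1-chloro-N,N,2-trimethylprop-1-en-1-amine, CH2Cl2, 0 °C to rt; then Et3N, PhMe, reflux, slow addition, 5 mM
Reagents that add atoms: none
Why: 1,4-Elimination of HCl gives the vinylketene, whose intramolecular crossed [2+2] cycloaddition (ketene carbonyl carbon to the less substituted alkene carbon) should close the cyclobutanone and both six-membered rings at once; addition is suprafacial on the E-alkene (C15 methyl syn, side chain anti to the three-carbon bridge), and the silyloxy centre directs the face by allylic 1,3-strain, fixing C4, C10 and C11.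

Step 13
Reactants: 23 silyl ether
Product: 24 2-hydroxy-4-methylidene-bicyclo[3.1.1]heptan-6-one
Conditions: HF·pyridine, pyridine, THF, 0 °C to rt
Reagents that add atoms: none
Why: Buffered fluoride desilylation frees the carbinol; retro-aldol is impossible because it would need a bridgehead enolate.

Step 14
Reactants: 24 hydroxy ketone
Product: 26 4,7-dimethylbicyclo[3.1.1]hept-3-ene-2,6-dione, via exo-methylene dione 25 (not isolated)
Conditions: DMP (1,1,1-triacetoxy-1,2-benziodoxol-3-one), NaHCO3, CH2Cl2, rt; then DBU (cat.), CH2Cl2, 0 °C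
Reagents that add atoms: none
Why: Periodinane oxidation followed by base-catalysed β,γ to α,β isomerization (the only enolizable direction) should give the verbenone-type enone and erase the directing stereocentre.

Step 15
Reactants: 26 enone cyclobutanone
Product: 27 6-(tosylhydrazono)bicyclo[3.1.1]hept-3-en-2-one
Conditions: TsNHNH2 (1.05 equiv), MgSO4, THF, rt
Reagents that add atoms: 4-methylbenzenesulfonohydrazide, Cc1ccc(cc1)S(=O)(=O)NN
Why: Hydrazone condensation should occur only at the strained cyclobutanone (the conjugated, hindered enone carbonyl is far less electrophilic), and neutral aprotic conditions avoid retro-Claisen opening of the non-enolizable 1,3-dione.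

Step 16
Reactants: 27 tosylhydrazone
Product: 30 13-O-PMB longipinenone diester, via cyclized tosylhydrazide 28 (not isolated), via alkyl diazene 29 (not isolated)
Conditions: Fe(acac)3 (30 mol%), PhSiH3 (slow addition), EtOH/THF, 50 °C, 5 mM; then MeOH, 65 °C
Reagents that add atoms: none
Why: Proposed new method: hydrogen atom transfer from an iron hydride to the CH2 terminus of the 1,1-disubstituted alkene should create the C14 methyl and a tertiary C6 radical that adds to the carbon of the C5 tosylhydrazone; the hydrazinyl radical is reduced by divalent iron and protonated to hydrazide 28, and warming expels 4-methylbenzenesulfinic acid and then N2 from diazene 29 to leave C5–H. The closest known reactions are the iron-hydride reductive coupling of alkenes with formaldehyde sulfonylhydrazones (traceless hydromethylation) and the five- and six-membered HAT cyclizations of alkenes onto ketone tosylhydrazones; new here are the seven-membered ring, the cyclobutanone-derived acceptor and the quaternary carbon formed. The ring C5–C6–C7–C8–C9–C10–C11 closes 7-exo-trig onto C=N, feasible because the C10 chain and the reacting lobe of C5 are syn-axial across the cyclobutane while the other face of C5 is blocked by the C1–C3 bridge. C6 is controlled by the adjacent C7 acetoxy centre (C7–O anti to the forming bond, the larger CH2OPMB arm eclipsing C7–H, the methyl gauche to C8), and C5 is fixed by the cage, since the chain can bond only anti to the enone bridge and the hydrogen then takes the one remaining position, syn to that bridge. The step needs HAT to the isolated 1,1-disubstituted alkene rather than to the enone or senecioate (both electron-poor trisubstituted alkenes that react much more slowly with the hydride) and cyclization faster than reduction of the radical (high dilution, slow silane addition). A ketone acceptor is avoided on purpose: a cyclobutyloxyl radical would ring-open, whereas the hydrazinyl radical cannot.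

Step 17
Reactants: 30 PMB ether
Product: 31 13-hydroxy longipinenone diester
Conditions: DDQ, CH2Cl2/pH 7 buffer (10:1), 0 °C
Reagents that add atoms: none
Why: Oxidative PMB cleavage under neutral conditions should free the primary alcohol without touching the enone or the esters and without promoting acetyl migration.

Step 18
Reactants: 31 primary alcohol; 32 angelic acid
Product: 34 target CNP0179010.1, via mixed anhydride 33 (not isolated)
Conditions: 2,4,6-trichlorobenzoyl chloride, Et3N, PhMe, rt; then 31, PhMe, 60 °C, no DMAP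
Reagents that add atoms: angelic acid 32, C/C=C(/C)C(=O)O
Why: Yamaguchi-type acylation through the mixed anhydride without a nucleophilic catalyst is the standard way to transfer an angeloyl group with retention of the Z geometry, and the primary neopentyl alcohol is the only free hydroxyl.

**Compound list**
1 | 2,3-dimethylfuran | Cc1occc1C | starting material
2 | (Z)-3-methyl-4-oxopent-2-enal | CC(=O)/C(C)=C\C=O | intermediate
3 | (E)-3-methyl-4-oxopent-2-enal | CC(=O)/C(C)=C/C=O | intermediate
4 | 3-methylbut-2-enoic acid (senecioic acid) | CC(C)=CC(=O)O | starting material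
5 | tert-butyl 3-methylbut-2-enoate | CC(C)=CC(=O)OC(C)(C)C | intermediate
6 | tert-butyl[(1-tert-butoxy-3-methylbuta-1,3-dien-1-yl)oxy]dimethylsilane | C=C(C)C=C(OC(C)(C)C)O[Si](C)(C)C(C)(C)C | intermediate
7 | tert-butyl (2E,5S,6E)-3,7-dimethyl-8-oxo-5-[(trichlorosilyl)oxy]nona-2,6-dienoate | CC(C)(C)OC(=O)/C=C(C)/C[C@H](O[Si](Cl)(Cl)Cl)/C=C(C)/C(C)=O | intermediate
8 | tert-butyl (2E,5S,6E)-5-hydroxy-3,7-dimethyl-8-oxonona-2,6-dienoate | CC(C)(C)OC(=O)/C=C(C)/C[C@H](O)/C=C(C)/C(C)=O | intermediate
9 | tert-butyl (2E,5S,6E)-5-[(tert-butyldimethylsilyl)oxy]-3,7-dimethyl-8-oxonona-2,6-dienoate | CC(C)(C)OC(=O)/C=C(C)/C[C@H](O[Si](C)(C)C(C)(C)C)/C=C(C)/C(C)=O | intermediate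
10 | 2-methylidenepropane-1,3-diol | C=C(CO)CO | starting material
11 | 2-{[(4-methoxybenzyl)oxy]methyl}prop-2-en-1-ol | C=C(CO)COCc1ccc(OC)cc1 | intermediate
12 | 2-{[(4-methoxybenzyl)oxy]methyl}prop-2-enal | C=C(C=O)COCc1ccc(OC)cc1 | intermediate
13 | diisopinocampheylboron enolate of 9 (2-boryloxy-1,3-diene) | CC(C)(C)OC(=O)/C=C(C)/C[C@H](O[Si](C)(C)C(C)(C)C)/C=C(C)/C(=C)OB([C@@H]1C[C@@H]2C[C@H]([C@H]1C)C2(C)C)[C@@H]1C[C@@H]2C[C@H]([C@H]1C)C2(C)C | intermediate
14 | diisopinocampheylboron aldolate of 15 | CC(C)(C)OC(=O)/C=C(C)/C[C@H](O[Si](C)(C)C(C)(C)C)/C=C(C)/C(=O)C[C@@H](OB([C@@H]1C[C@@H]2C[C@H]([C@H]1C)C2(C)C)[C@@H]1C[C@@H]2C[C@H]([C@H]1C)C2(C)C)C(=C)COCc1ccc(OC)cc1 | intermediate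
15 | tert-butyl (2E,5S,6E,10R)-5-[(tert-butyldimethylsilyl)oxy]-10-hydroxy-11-{[(4-methoxybenzyl)oxy]methyl}-3,7-dimethyl-8-oxododeca-2,6,11-trienoate | CC(C)(C)OC(=O)/C=C(C)/C[C@H](O[Si](C)(C)C(C)(C)C)/C=C(C)/C(=O)C[C@@H](O)C(=C)COCc1ccc(OC)cc1 | intermediate
16 | acetaldehyde | CC=O | starting material
17 | tert-butyl (2E,5S,6E,8R,10R)-10-acetoxy-5-[(tert-butyldimethylsilyl)oxy]-8-hydroxy-11-{[(4-methoxybenzyl)oxy]methyl}-3,7-dimethyldodeca-2,6,11-trienoate | CC(C)(C)OC(=O)/C=C(C)/C[C@H](O[Si](C)(C)C(C)(C)C)/C=C(C)/[C@H](O)C[C@@H](OC(C)=O)C(=C)COCc1ccc(OC)cc1 | intermediate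
18 | tert-butyl (2E,5S,6E,8R,10R)-10-acetoxy-5-[(tert-butyldimethylsilyl)oxy]-11-{[(4-methoxybenzyl)oxy]methyl}-3,7-dimethyl-8-[(3-methylbut-2-enoyl)oxy]dodeca-2,6,11-trienoate | CC(C)(C)OC(=O)/C=C(C)/C[C@H](O[Si](C)(C)C(C)(C)C)/C=C(C)/[C@H](OC(=O)C=C(C)C)C[C@@H](OC(C)=O)C(=C)COCc1ccc(OC)cc1 | intermediate
19 | trimethylsilyl ester of acid 20 | C[Si](C)(C)OC(=O)/C=C(C)/C[C@H](O[Si](C)(C)C(C)(C)C)/C=C(C)/[C@H](OC(=O)C=C(C)C)C[C@@H](OC(C)=O)C(=C)COCc1ccc(OC)cc1 | intermediate
20 | (2E,5S,6E,8R,10R)-10-acetoxy-5-[(tert-butyldimethylsilyl)oxy]-11-{[(4-methoxybenzyl)oxy]methyl}-3,7-dimethyl-8-[(3-methylbut-2-enoyl)oxy]dodeca-2,6,11-trienoic acid | OC(=O)/C=C(C)/C[C@H](O[Si](C)(C)C(C)(C)C)/C=C(C)/[C@H](OC(=O)C=C(C)C)C[C@@H](OC(C)=O)C(=C)COCc1ccc(OC)cc1 | intermediate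
21 | acid chloride of 20 | ClC(=O)/C=C(C)/C[C@H](O[Si](C)(C)C(C)(C)C)/C=C(C)/[C@H](OC(=O)C=C(C)C)C[C@@H](OC(C)=O)C(=C)COCc1ccc(OC)cc1 | intermediate
22 | vinylketene (3-methylidene ketene) from 21 | O=C=CC(=C)C[C@H](O[Si](C)(C)C(C)(C)C)/C=C(C)/[C@H](OC(=O)C=C(C)C)C[C@@H](OC(C)=O)C(=C)COCc1ccc(OC)cc1 | intermediate
23 | (2S)-2-[(tert-butyldimethylsilyl)oxy]-7-methyl-4-methylidenebicyclo[3.1.1]heptan-6-one bearing at C7, anti to the C2–C4 bridge, the (1R,3R)-3-acetoxy-4-{[(4-methoxybenzyl)oxy]methyl}-1-[(3-methylbut-2-enoyl)oxy]pent-4-en-1-yl chain; silyloxy group on the side of the C6 carbonyl; ring configuration as in the SMILES | O=C1[C@@H]2C(=C)C[C@H](O[Si](C)(C)C(C)(C)C)[C@H]1[C@]2(C)[C@H](OC(=O)C=C(C)C)C[C@@H](OC(C)=O)C(=C)COCc1ccc(OC)cc1 | intermediate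
24 | 2-hydroxy analogue of 23 (free carbinol, same configuration) | O=C1[C@@H]2C(=C)C[C@H](O)[C@H]1[C@]2(C)[C@H](OC(=O)C=C(C)C)C[C@@H](OC(C)=O)C(=C)COCc1ccc(OC)cc1 | intermediate
25 | 7-methyl-4-methylidenebicyclo[3.1.1]heptane-2,6-dione with the same C7 chain | O=C1[C@@H]2C(=C)CC(=O)[C@H]1[C@]2(C)[C@H](OC(=O)C=C(C)C)C[C@@H](OC(C)=O)C(=C)COCc1ccc(OC)cc1 | intermediate
26 | 4,7-dimethylbicyclo[3.1.1]hept-3-ene-2,6-dione with the same C7 chain (chain anti to the enone bridge) | O=C1[C@@H]2C(C)=CC(=O)[C@H]1[C@]2(C)[C@H](OC(=O)C=C(C)C)C[C@@H](OC(C)=O)C(=C)COCc1ccc(OC)cc1 | intermediate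
27 | 6-(4-methylbenzenesulfonylhydrazono) derivative of 26 (C=N geometry not defined) | Cc1ccc(cc1)S(=O)(=O)NN=C1[C@@H]2C(C)=CC(=O)[C@H]1[C@]2(C)[C@H](OC(=O)C=C(C)C)C[C@@H](OC(C)=O)C(=C)COCc1ccc(OC)cc1 | intermediate
28 | 30 carrying a 2-tosylhydrazinyl group on C5 in place of hydrogen (syn to the enone bridge) | Cc1ccc(cc1)S(=O)(=O)NN[C@]12[C@@H]3C(C)=CC(=O)[C@H]1[C@]3(C)[C@H](OC(=O)C=C(C)C)C[C@@H](OC(C)=O)[C@]2(C)COCc1ccc(OC)cc1 | intermediate
29 | 30 carrying a diazenyl group (N=NH) on C5 in place of hydrogen (syn to the enone bridge) | N=N[C@]12[C@@H]3C(C)=CC(=O)[C@H]1[C@]3(C)[C@H](OC(=O)C=C(C)C)C[C@@H](OC(C)=O)[C@]2(C)COCc1ccc(OC)cc1 | intermediate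
30 | (4R,5S,6S,7R,9R,10R,11R)-7-acetoxy-13-[(4-methoxybenzyl)oxy]-9-[(3-methylbut-2-enoyl)oxy]longipin-2-en-1-one (7-OAc and 9-OSen trans; C13 on the side of C11, C14 methyl on the side of C4) | [C@H]12[C@@H]3C(C)=CC(=O)[C@H]1[C@]3(C)[C@H](OC(=O)C=C(C)C)C[C@@H](OC(C)=O)[C@]2(C)COCc1ccc(OC)cc1 | intermediate
31 | (4R,5S,6S,7R,9R,10R,11R)-7-acetoxy-13-hydroxy-9-[(3-methylbut-2-enoyl)oxy]longipin-2-en-1-one | [C@H]12[C@@H]3C(C)=CC(=O)[C@H]1[C@]3(C)[C@H](OC(=O)C=C(C)C)C[C@@H](OC(C)=O)[C@]2(C)CO | intermediate
32 | angelic acid, (Z)-2-methylbut-2-enoic acid | C/C=C(/C)C(=O)O | starting material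
33 | (Z)-2-methylbut-2-enoic 2,4,6-trichlorobenzoic anhydride | C/C=C(/C)C(=O)OC(=O)c1c(Cl)cc(Cl)cc1Cl | intermediate
34 | CNP0179010.1, (4R,5S,6S,7R,9R,10R,11R)-7-acetoxy-13-{[(2Z)-2-methylbut-2-enoyl]oxy}-9-[(3-methylbut-2-enoyl)oxy]longipin-2-en-1-one | [C@H]12[C@@H]3C(C)=CC(=O)[C@H]1[C@]3(C)[C@H](OC(=O)C=C(C)C)C[C@@H](OC(C)=O)[C@]2(C)COC(=O)/C(C)=C\C | target

**Step count**
Total: 18 steps. Longest linear sequence: 15 steps (steps 2, 3, 4, 5 and 8 to 18, from 3-methylbut-2-enoic acid).

**Steps most likely to fail**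

Step 16 (proposed new method). The tertiary radical may be reduced by the iron hydride before the slow seven-membered closure, the facial course at C6 may be poorly controlled, or the hydrazide may not lose sulfinate cleanly. The fallback separates radical generation from hydride delivery and uses a radical acceptor that fragments on its own. It sets out from dione 26: cobalt-mediated Markovnikov hydrobromination by hydrogen atom transfer (Co(acac)2, t-BuOOH, Et3SiH, 4-methylbenzenesulfonyl bromide) should give the tertiary bromide F1. Condensation of its cyclobutanone with 1-amino-2-phenylaziridine gives the N-aziridinylimine F2. Bu3SnH added by syringe pump with AIBN in benzene at 80 °C generates the same C6 radical by bromine abstraction; it cyclizes onto C=N, the aziridinylaminyl radical fragments to styrene and N2, and the C5 radical takes hydrogen from the stannane, returning to the route at 30. If the C6 ratio is still poor, a bulkier silyl ether in place of PMB on O13 would strengthen the bias, but that is a change of conditions only.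

Step 12. The ketene faces an alkene flanked by two allylic C–O bonds, so dimerization may outrun cycloaddition, and the face selectivity set by the silyloxy centre may be eroded by the C9 stereocentre. The fallback uses the more electrophilic keteniminium cycloaddition. It sets out from acid 20: carbodiimide coupling with dimethylamine gives the amide F3. Tf2O and 2,6-di-tert-butyl-4-methylpyridine in 1,2-dichloroethane generate the vinylketeniminium ion, whose intramolecular [2+2] cycloaddition gives the cyclobutaniminium triflate F4. Hydrolysis with aqueous NaHCO3 gives ketone 23, where the route is rejoined.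

Step 18. Under the warm basic acylation the angelate may isomerize to the tiglate, or the C7 acetyl group may migrate to the free primary oxygen before acylation. The fallback builds the Z-alkene on the ester. It sets out from alcohol 31: carbodiimide coupling with 2-[bis(2,2,2-trifluoroethoxy)phosphoryl]propanoic acid at 0 °C gives the phosphonate ester F5. Still–Gennari olefination (KN(SiMe3)2, 18-crown-6, THF, −78 °C, acetaldehyde) should then give the Z-2-methylbut-2-enoate, which is target 34.

Further compounds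
F1 | step 16 | tertiary bromide from Markovnikov hydrobromination of 26 (C–Br centre as a mixture) | O=C1[C@@H]2C(C)=CC(=O)[C@H]1[C@]2(C)[C@H](OC(=O)C=C(C)C)C[C@@H](OC(C)=O)C(C)(Br)COCc1ccc(OC)cc1
F2 | step 16 | N-(2-phenylaziridin-1-yl)imine of the cyclobutanone of F1 | C1(c2ccccc2)CN1N=C3[C@@H]4C(C)=CC(=O)[C@H]3[C@]4(C)[C@H](OC(=O)C=C(C)C)C[C@@H](OC(C)=O)C(C)(Br)COCc1ccc(OC)cc1
F3 | step 12 | N,N-dimethylamide of acid 20 | CN(C)C(=O)/C=C(C)/C[C@H](O[Si](C)(C)C(C)(C)C)/C=C(C)/[C@H](OC(=O)C=C(C)C)C[C@@H](OC(C)=O)C(=C)COCc1ccc(OC)cc1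
F4 | step 12 | N,N-dimethyl cyclobutaniminium triflate corresponding to ketone 23 | C[N+](C)=C1[C@@H]2C(=C)C[C@H](O[Si](C)(C)C(C)(C)C)[C@H]1[C@]2(C)[C@H](OC(=O)C=C(C)C)C[C@@H](OC(C)=O)C(=C)COCc1ccc(OC)cc1.[O-]S(=O)(=O)C(F)(F)F
F5 | step 18 | 13-O-{2-[bis(2,2,2-trifluoroethoxy)phosphoryl]propanoyl} ester of 31 | [C@H]12[C@@H]3C(C)=CC(=O)[C@H]1[C@]3(C)[C@H](OC(=O)C=C(C)C)C[C@@H](OC(C)=O)[C@]2(C)COC(=O)C(C)P(=O)(OCC(F)(F)F)OCC(F)(F)F
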